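The seven-membered ring holds a 1,3-dioxygenated C5–C6–C7 unit (azulene numbering: C5 ester carbinol, C6 methylene, C7 tertiary carbinol), the imprint of a ketene. Everything rests on disconnecting C5–C6 and C7–C8: the ring shrinks to a cyclopentanone in which C5 and C8 are joined. The key step is the regioselective [2+2] cycloaddition of dichloroketene to the C5=C8 silyl enol ether of an all-trans 2-isopropyl-3-methallyl-4-vinylcyclopentanone, made by two anti-selective conjugate additions; it forms both bonds at once. Strain-driven fragmentation of the temporary C5–C8 bond then gives the cycloheptenone, ring-closing metathesis the trans-fused cyclopentene, and hydroxyl-directed epoxidation with hydride opening the C5/C7 stereocenters.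

Key step: step 5

Remark (assumption): the (S)-enantiomer of silyl ether 1 is taken to be commercial like its antipode; bicyclic compounds carry azulene locants (C1/C2 cyclopentene or epoxide carbons, C3a/C8a ring fusion, C4 isopropyl, C5 and C7 carbinols); the carbinol centre of 10 is destroyed again within step 7, so 10 is drawn without configuration at that carbon.

Step 1
Reactants: 1 (S)-4-(tert-butyldimethylsilyloxy)cyclopent-2-en-1-one
Product: 2 (S)-4-(tert-butyldimethylsilyloxy)-2-iodocyclopent-2-en-1-one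
Conditions: I2, pyridine, CH2Cl2, 0 °C to rt
Reagents that add atoms: iodine, II
Why: α-Iodination of the enone by pyridine conjugate addition, iodination of the enolate and elimination (Baylis–Hillman-type α-halogenation) should place iodine on C2 only and leaves the C4 stereocenter untouched.

Step 2
Reactants: 2 (S)-4-(tert-butyldimethylsilyloxy)-2-iodocyclopent-2-en-1-one
Product: 3 (S)-4-(tert-butyldimethylsilyloxy)-2-isopropylcyclopent-2-en-1-one
Conditions: i-PrZnBr, Pd(OAc)2 (2 mol%), CPhos (4 mol%), THF, rt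
Reagents that add atoms: isopropylzinc bromide, CC(C)[Zn]Br
Why: Negishi cross-coupling of the α-iodoenone with a secondary alkylzinc halide, with CPhos favouring reductive elimination over β-hydride isomerisation, should install the isopropyl group without touching the silyl ether.

Step 3
Reactants: 3 (S)-4-(tert-butyldimethylsilyloxy)-2-isopropylcyclopent-2-en-1-one
Product: 6 (4R,5S)-5-isopropyl-4-(2-methylallyl)cyclopent-2-en-1-one, via bis-silyl enol ether 4 (not isolated), via siloxy ketone 5 (not isolated)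
Conditions: 2-methylallylmagnesium chloride, CuBr·SMe2 (1.1 equiv), TMSCl, THF, −78 °C; 1 M HCl work-up; then DBU, CH2Cl2, rt
Reagents that add atoms: 2-methylallylmagnesium chloride, CC(=C)C[Mg]Cl
Why: Conjugate addition of the allylcopper reagent (TMSCl-accelerated 1,4-addition) should occur anti to the C4 silyloxy group, hydrolysis of enol ether 4 protonates C2 to the favoured trans isopropyl ketone 5, and E1cB loss of silanol with DBU relays the chirality of the expendable C–O centre to the C4 and C5 centres of 6.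

Step 4
Reactants: 6 (4R,5S)-5-isopropyl-4-(2-methylallyl)cyclopent-2-en-1-one
Product: 7 (3R,4R,5S)-5-isopropyl-4-(2-methylallyl)-1-(trimethylsilyloxy)-3-vinylcyclopent-1-ene
Conditions: vinylmagnesium bromide, CuBr·SMe2 (10 mol%), TMSCl, THF, −78 °C; Et3N, pentane, filtration
Reagents that add atoms: vinylmagnesium bromide, C=C[Mg]Br; chlorotrimethylsilane, C[Si](C)(C)Cl
Why: Copper-catalysed 1,4-addition of the vinyl Grignard reagent should occur anti to the neighbouring methallyl group, setting the future C8a, and silyl trapping fixes the enolate regiospecifically on the unsubstituted side, as the key step requires.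

Step 5
Reactants: 7 (3R,4R,5S)-5-isopropyl-4-(2-methylallyl)-1-(trimethylsilyloxy)-3-vinylcyclopent-1-ene
Product: 8 (1S,2S,3R,4R,5S)-7,7-dichloro-2-isopropyl-3-(2-methylallyl)-1-(trimethylsilyloxy)-4-vinylbicyclo[3.2.0]heptan-6-one
Conditions: Cl2CHCOCl, Et3N, hexane, rt (slow addition)
Reagents that add atoms: dichloroacetyl chloride, O=C(Cl)C(Cl)Cl
Why: Et3N dehydrochlorinates dichloroacetyl chloride to dichloroketene, whose electrophilic central carbon is attacked by the nucleophilic enol carbon (C5 of 8) while the dichloromethylene carbon bonds to the silyloxy carbon (C1 of 8), in a concerted but highly asynchronous [π2s+π2a] cycloaddition whose limiting form is a silyloxocarbenium/dichloroenolate zwitterion; the new bonds C5–C6 and C1–C7 of 8 are the future C7–C8 and C5–C6 bonds of the hydroazulene. The closest known reaction type is the dichloroketene–silyl enol ether [2+2] cycloaddition used for two-carbon ring expansion of cycloalkanones. The cyclobutanone ring closes by cycloaddition (in the stepwise limit a 4-exo-trig collapse of the enolate carbon onto the oxocarbenium carbon), and the four-membered ring enforces a cis ring fusion. The two new stereocenters C1 and C5 are set by approach of the ketene anti to the flanking C2 isopropyl and C4 vinyl groups, but both are temporary and vanish when the C1–C5 bond is broken in step 7. The step needs regioselectivity (carbonyl carbon to C5, CCl2 to C1), secured by the polarity of the enol ether, and chemoselectivity for the enol ether over the vinyl and methallyl groups, secured because amine-generated dichloroketene adds only to electron-rich alkenes.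

Step 6
Reactants: 8 (1S,2S,3R,4R,5S)-7,7-dichloro-2-isopropyl-3-(2-methylallyl)-1-(trimethylsilyloxy)-4-vinylbicyclo[3.2.0]heptan-6-one
Product: 9 (1S,2S,3R,4R,5S)-2-isopropyl-3-(2-methylallyl)-1-(trimethylsilyloxy)-4-vinylbicyclo[3.2.0]heptan-6-one
Conditions: Zn dust, AcOH, i-PrOH/H2O, 0 °C
Reagents that add atoms: none

Why: Zinc reduction of the α,α-dichloroketone via zinc enolates (reductive dehalogenation) should remove both chlorines while the cold, weakly acidic medium spares the tertiary silyl ether and the alkenes.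

Step 7
Reactants: 9 (1S,2S,3R,4R,5S)-2-isopropyl-3-(2-methylallyl)-1-(trimethylsilyloxy)-4-vinylbicyclo[3.2.0]heptan-6-one
Product: 12 (5R,6R,7S)-7-isopropyl-3-methyl-6-(2-methylallyl)-5-vinylcyclohept-2-en-1-one, via tertiary cyclobutanol 10 (not isolated), via deconjugated enone 11 (not isolated)
Conditions: MeMgBr, THF, −78 °C; aq. HCl quench; then TsOH·H2O (10 mol%), CH2Cl2, rt
Reagents that add atoms: methylmagnesium bromide, C[Mg]Br
Why: Grignard 1,2-addition to the strained cyclobutanone gives carbinol 10, whose acid-promoted ionisation should trigger a Grob-type (retro-Prins) fragmentation in which the silyloxy oxygen pushes and the more substituted ring-fusion bond C1–C5 breaks (the bond that also cleaves in the retro-aldol opening of such adducts), expelling trimethylsilanol to give 11, which the acid equilibrates to the conjugated enone 12; no stereocenter is created and the epimerisable C7 stays in its favoured trans arrangement.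

Step 8
Reactants: 12 (5R,6R,7S)-7-isopropyl-3-methyl-6-(2-methylallyl)-5-vinylcyclohept-2-en-1-one
Product: 13 (3aR,4S,8aS)-4-isopropyl-2,7-dimethyl-3,3a,8,8a-tetrahydroazulen-5(4H)-one
Conditions: second-generation Grubbs catalyst RuCl2(=CHPh)(PCy3)(H2IMes) (5 mol%), CH2Cl2, 40 °C
Reagents that add atoms: none

Why: Ring-closing metathesis between the vinyl and the 1,1-disubstituted methallyl alkene should close the trisubstituted cyclopentene, the trans-diequatorial side chains giving the trans-fused bicycle while the electron-poor trisubstituted enone alkene stays a bystander.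

Step 9
Reactants: 13 (3aR,4S,8aS)-4-isopropyl-2,7-dimethyl-3,3a,8,8a-tetrahydroazulen-5(4H)-one
Product: 14 (3aR,4S,5S,8aS)-4-isopropyl-2,7-dimethyl-3,3a,4,5,8,8a-hexahydroazulen-5-ol
Conditions: Li[HB(s-Bu)3], THF, −78 °C; H2O
Reagents that add atoms: none

Why: 1,2-Reduction of the β,β-disubstituted enone by the bulky borohydride should deliver hydride to the carbonyl face opposite the adjacent isopropyl group, setting C5 with the hydroxyl cis to isopropyl.

Step 10
Reactants: 14 (3aR,4S,5S,8aS)-4-isopropyl-2,7-dimethyl-3,3a,4,5,8,8a-hexahydroazulen-5-ol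
Product: 15 (3aR,4S,5S,6S,7R,8aS)-6,7-epoxy-4-isopropyl-2,7-dimethyl-3,3a,4,5,6,7,8,8a-octahydroazulen-5-ol
Conditions: VO(acac)2 (5 mol%), t-BuOOH, CH2Cl2, 0 °C to rt
Reagents that add atoms: tert-butyl hydroperoxide, CC(C)(C)OO
Why: Hydroxyl-directed vanadium-catalysed epoxidation delivers oxygen to the C6=C7 alkene from the face of the C5 hydroxyl (reliably syn in cycloheptenols), setting C7, and leaves the undirected C1=C2 alkene untouched.

Step 11
Reactants: 15 (3aR,4S,5S,6S,7R,8aS)-6,7-epoxy-4-isopropyl-2,7-dimethyl-3,3a,4,5,6,7,8,8a-octahydroazulen-5-ol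
Product: 16 (3aR,4S,5R,7R,8aS)-4-isopropyl-2,7-dimethyl-3,3a,4,5,6,7,8,8a-octahydroazulene-5,7-diol
Conditions: LiAlH4, THF, 0 °C to rt; aqueous work-up
Reagents that add atoms: none

Why: SN2 hydride opening of the trisubstituted epoxide at the less substituted C6 keeps the C7–O bond, so the tertiary alcohol should emerge cis to the C5 hydroxyl.

Step 12
Reactants: 16 (3aR,4S,5R,7R,8aS)-4-isopropyl-2,7-dimethyl-3,3a,4,5,6,7,8,8a-octahydroazulene-5,7-diol
Product: 17 (1S,2R,3aR,4S,5R,7R,8aS)-1,2-epoxy-4-isopropyl-2,7-dimethyldecahydroazulene-5,7-diol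
Conditions: mCPBA, CH2Cl2, 0 °C
Reagents that add atoms: 3-chloroperbenzoic acid, OOC(=O)c1cccc(Cl)c1
Why: Prilezhaev epoxidation of the trisubstituted cyclopentene should occur on the face of the C3a hydrogen, anti to the pseudoaxial allylic C8a–H (torsional control in the envelope) and on the side of the two hydroxyls that can hydrogen-bond to the peracid, setting C1 and C2.

Step 13
Reactants: 17 (1S,2R,3aR,4S,5R,7R,8aS)-1,2-epoxy-4-isopropyl-2,7-dimethyldecahydroazulene-5,7-diol; 18 3-(benzyloxy)-4-methoxybenzoic acid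
Product: 19 (1S,2R,3aR,4S,5R,7R,8aS)-1,2-epoxy-7-hydroxy-4-isopropyl-2,7-dimethyldecahydroazulen-5-yl 3-(benzyloxy)-4-methoxybenzoate
Conditions: DCC, DMAP, CH2Cl2, rt
Reagents that add atoms: none

Why: Steglich esterification should acylate the secondary C5 hydroxyl selectively over the tertiary C7 hydroxyl and is mild enough for the epoxide.

Step 14
Reactants: 19 (1S,2R,3aR,4S,5R,7R,8aS)-1,2-epoxy-7-hydroxy-4-isopropyl-2,7-dimethyldecahydroazulen-5-yl 3-(benzyloxy)-4-methoxybenzoate
Product: 20 (1S,2R,3aR,4S,5R,7R,8aS)-1,2-epoxy-7-hydroxy-4-isopropyl-2,7-dimethyldecahydroazulen-5-yl 3-hydroxy-4-methoxybenzoate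
Conditions: H2 (1 atm), Pd/C, EtOAc, rt
Reagents that add atoms: none

Why: Hydrogenolysis of the benzyl ether should free the phenol under neutral conditions that leave the aliphatic epoxide, the aryl ester and the tertiary alcohol intact.

Compound list
1 | (S)-4-(tert-butyldimethylsilyloxy)cyclopent-2-en-1-one | O=C1C[C@H](O[Si](C)(C)C(C)(C)C)C=C1 | starting material
2 | (S)-4-(tert-butyldimethylsilyloxy)-2-iodocyclopent-2-en-1-one | O=C1C[C@H](O[Si](C)(C)C(C)(C)C)C=C1I | intermediate
3 | (S)-4-(tert-butyldimethylsilyloxy)-2-isopropylcyclopent-2-en-1-one | O=C1C[C@H](O[Si](C)(C)C(C)(C)C)C=C1C(C)C | intermediate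
4 | (3S,4S)-4-(tert-butyldimethylsilyloxy)-2-isopropyl-3-(2-methylallyl)-1-(trimethylsilyloxy)cyclopent-1-ene | C[Si](C)(C)OC1=C(C(C)C)[C@H](CC(C)=C)[C@@H](O[Si](C)(C)C(C)(C)C)C1 | intermediate
5 | (2S,3S,4S)-4-(tert-butyldimethylsilyloxy)-2-isopropyl-3-(2-methylallyl)cyclopentan-1-one | O=C1C[C@H](O[Si](C)(C)C(C)(C)C)[C@@H](CC(C)=C)[C@@H]1C(C)C | intermediate
6 | (4R,5S)-5-isopropyl-4-(2-methylallyl)cyclopent-2-en-1-one | O=C1C=C[C@@H](CC(C)=C)[C@@H]1C(C)C | intermediate
7 | (3R,4R,5S)-5-isopropyl-4-(2-methylallyl)-1-(trimethylsilyloxy)-3-vinylcyclopent-1-ene | C[Si](C)(C)OC1=C[C@H](C=C)[C@@H](CC(C)=C)[C@@H]1C(C)C | intermediate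
8 | (1S,2S,3R,4R,5S)-7,7-dichloro-2-isopropyl-3-(2-methylallyl)-1-(trimethylsilyloxy)-4-vinylbicyclo[3.2.0]heptan-6-one | O=C1C(Cl)(Cl)[C@@]2(O[Si](C)(C)C)[C@@H]1[C@H](C=C)[C@@H](CC(C)=C)[C@@H]2C(C)C | intermediate
9 | (1S,2S,3R,4R,5S)-2-isopropyl-3-(2-methylallyl)-1-(trimethylsilyloxy)-4-vinylbicyclo[3.2.0]heptan-6-one | O=C1C[C@@]2(O[Si](C)(C)C)[C@@H]1[C@H](C=C)[C@@H](CC(C)=C)[C@@H]2C(C)C | intermediate
10 | 2-isopropyl-6-methyl-3-(2-methylallyl)-1-(trimethylsilyloxy)-4-vinylbicyclo[3.2.0]heptan-6-ol (ring centres as in 9; C6 either way) | CC1(O)C[C@@]2(O[Si](C)(C)C)[C@@H]1[C@H](C=C)[C@@H](CC(C)=C)[C@@H]2C(C)C | intermediate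
11 | (5R,6R,7S)-7-isopropyl-3-methyl-6-(2-methylallyl)-5-vinylcyclohept-3-en-1-one | O=C1CC(C)=C[C@H](C=C)[C@@H](CC(C)=C)[C@@H]1C(C)C | intermediate
12 | (5R,6R,7S)-7-isopropyl-3-methyl-6-(2-methylallyl)-5-vinylcyclohept-2-en-1-one | O=C1C=C(C)C[C@H](C=C)[C@@H](CC(C)=C)[C@@H]1C(C)C | intermediate
13 | (3aR,4S,8aS)-4-isopropyl-2,7-dimethyl-3,3a,8,8a-tetrahydroazulen-5(4H)-one | O=C1C=C(C)C[C@@H]2C=C(C)C[C@H]2[C@@H]1C(C)C | intermediate
14 | (3aR,4S,5S,8aS)-4-isopropyl-2,7-dimethyl-3,3a,4,5,8,8a-hexahydroazulen-5-ol | O[C@@H]1C=C(C)C[C@@H]2C=C(C)C[C@H]2[C@@H]1C(C)C | intermediate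
15 | (3aR,4S,5S,6S,7R,8aS)-6,7-epoxy-4-isopropyl-2,7-dimethyl-3,3a,4,5,6,7,8,8a-octahydroazulen-5-ol | O[C@@H]1[C@@H]2O[C@]2(C)C[C@@H]3C=C(C)C[C@H]3[C@@H]1C(C)C | intermediate
16 | (3aR,4S,5R,7R,8aS)-4-isopropyl-2,7-dimethyl-3,3a,4,5,6,7,8,8a-octahydroazulene-5,7-diol | O[C@@H]1C[C@](C)(O)C[C@@H]2C=C(C)C[C@H]2[C@@H]1C(C)C | intermediate
17 | (1S,2R,3aR,4S,5R,7R,8aS)-1,2-epoxy-4-isopropyl-2,7-dimethyldecahydroazulene-5,7-diol | O[C@@H]1C[C@](C)(O)C[C@H]2[C@@H](C[C@@]3(C)O[C@@H]23)[C@@H]1C(C)C | intermediate
18 | 3-(benzyloxy)-4-methoxybenzoic acid | COc1ccc(C(=O)O)cc1OCc1ccccc1 | starting material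
19 | (1S,2R,3aR,4S,5R,7R,8aS)-1,2-epoxy-7-hydroxy-4-isopropyl-2,7-dimethyldecahydroazulen-5-yl 3-(benzyloxy)-4-methoxybenzoate | COc1ccc(C(=O)O[C@@H]2C[C@](C)(O)C[C@H]3[C@@H](C[C@@]4(C)O[C@@H]34)[C@@H]2C(C)C)cc1OCc1ccccc1 | intermediate
20 | (1S,2R,3aR,4S,5R,7R,8aS)-1,2-epoxy-7-hydroxy-4-isopropyl-2,7-dimethyldecahydroazulen-5-yl 3-hydroxy-4-methoxybenzoate (CNP0106636.1) | COc1ccc(C(=O)O[C@@H]2C[C@](C)(O)C[C@H]3[C@@H](C[C@@]4(C)O[C@@H]34)[C@@H]2C(C)C)cc1O | target

Total step count: 14. Longest linear sequence: 14 steps (1 to 20; acid 18 enters at step 13).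

Steps most likely to fail

Step 7. The fragmentation may take the wrong course: cleavage of the C1–C7 bond instead of the ring-fusion bond, plain dehydration of the tertiary cyclobutanol, or incomplete migration of the double bond into conjugation. Fallback: setting out from 9, the retro-aldol opening known for β-silyloxy cyclobutanones (AcOH, i-PrOH/H2O, 80 °C) should give (4S,5R,6R)-4-isopropyl-5-(2-methylallyl)-6-vinylcycloheptane-1,3-dione F1. Triflation at the less hindered oxygen, remote from the isopropyl group (Tf2O, 2,6-lutidine, CH2Cl2, −78 °C), should give (4S,5R,6R)-4-isopropyl-5-(2-methylallyl)-3-oxo-6-vinylcyclohept-1-en-1-yl trifluoromethanesulfonate F2. Cross-coupling of this vinylogous triflate with MeMgBr under Fe(acac)3 catalysis (THF/NMP, −30 °C) installs the methyl group and comes back to the route at 12.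

Step 12. Facial selectivity in the epoxidation of the cyclopentene may be poor or reversed, because the allylic and homoallylic ring-fusion centres bias opposite faces. Fallback: setting out from 16, NBS in aqueous DME should form the bromonium ion on the face the peracid prefers, and water opens it at the tertiary C2 from the other side to give (1R,2R,3aS,4S,5R,7R,8aS)-1-bromo-4-isopropyl-2,7-dimethyldecahydroazulene-2,5,7-triol F3. K2CO3 in MeOH then closes the oxirane with inversion at C1, which places the epoxide on the face opposite to the one reached by direct epoxidation and comes back to the route at 17.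

Step 9. Hydride may be delivered to the wrong face of the C5 carbonyl, because the conformation of the cycloheptenone is hard to predict. Fallback: setting out from 13, Luche reduction (NaBH4, CeCl3·7H2O, MeOH, −78 °C) is used to reach the C5 epimer (3aR,4S,5R,8aS)-4-isopropyl-2,7-dimethyl-3,3a,4,5,8,8a-hexahydroazulen-5-ol F4 cleanly. Mitsunobu inversion with 4-nitrobenzoic acid (PPh3, DIAD, THF) should give (3aR,4S,5S,8aS)-4-isopropyl-2,7-dimethyl-3,3a,4,5,8,8a-hexahydroazulen-5-yl 4-nitrobenzoate F5, and methanolysis (K2CO3, MeOH) comes back to the route at 14.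

Further compounds
F1 | step 7 | (4S,5R,6R)-4-isopropyl-5-(2-methylallyl)-6-vinylcycloheptane-1,3-dione | O=C1CC(=O)C[C@H](C=C)[C@@H](CC(C)=C)[C@@H]1C(C)C
F2 | step 7 | (4S,5R,6R)-4-isopropyl-5-(2-methylallyl)-3-oxo-6-vinylcyclohept-1-en-1-yl trifluoromethanesulfonate | O=C1C=C(OS(=O)(=O)C(F)(F)F)C[C@H](C=C)[C@@H](CC(C)=C)[C@@H]1C(C)C
F3 | step 12 | (1R,2R,3aS,4S,5R,7R,8aS)-1-bromo-4-isopropyl-2,7-dimethyldecahydroazulene-2,5,7-triol | O[C@@H]1C[C@](C)(O)C[C@H]2[C@@H](C[C@@](C)(O)[C@@H]2Br)[C@@H]1C(C)C
F4 | step 9 | (3aR,4S,5R,8aS)-4-isopropyl-2,7-dimethyl-3,3a,4,5,8,8a-hexahydroazulen-5-ol | O[C@H]1C=C(C)C[C@@H]2C=C(C)C[C@H]2[C@@H]1C(C)C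
F5 | step 9 | (3aR,4S,5S,8aS)-4-isopropyl-2,7-dimethyl-3,3a,4,5,8,8a-hexahydroazulen-5-yl 4-nitrobenzoate | O=C(O[C@@H]1C=C(C)C[C@@H]2C=C(C)C[C@H]2[C@@H]1C(C)C)c1ccc(cc1)[N+](=O)[O-]
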